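**Retrosynthetic overview**

1. The target is reached from a fully protected tetralin (tert-butyl ester, MOM aryl ether, TBS ether) by desilylation, acylation with 3-phenylpropanoyl chloride and a final acid deprotection.
2. Key disconnection: the bond in ring B (the saturated six-membered ring) between the benzylic CH that carries the side chain and the ring CH2 next to it. The precursor is an open-chain primary bromide bearing an E trisubstituted styrene; one copper hydride hydroalkylation closes ring B and sets both neighbouring CH centres.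
3. Enabling feature: that ring CH is benzylic to ring A (the benzene ring) and its chain neighbour is a CH(CH3). Two vicinal C–H centres, one of them benzylic, are the syn H/C adduct of an aryl–CH=C(CH3)–alkyl unit, and the ring CH2 to be bonded sits at the end of a three-carbon arm on the other ortho carbon of ring A.
4. The styrene comes from an aryl triflate and an (E)-2-methylalkenyl metal (zirconium-catalysed methylalumination of a chiral-pool alkyne, then Negishi coupling). The aryl triflate comes from 4-bromo-3,5-dihydroxybenzoic acid by Suzuki coupling and asymmetric conjugate reduction, which sets the ring-methyl centre.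
5. Ring order: ring A is bought; ring B is the only ring formed (step 12).

Key step: step 12

Assumption: the β-boryl crotonate of step 3 is taken as purchasable (otherwise one step from ethyl but-2-ynoate), and the sense of induction of the DTBM-SEGPHOS copper hydride catalysts in steps 5 and 12 is assigned as written; the other ligand enantiomer would be used if a trial run shows the opposite sense.

**Route**

Step 1
Reactants: 1 4-bromo-3,5-dihydroxybenzoic acid
Product: 2 tert-butyl 4-bromo-3,5-dihydroxybenzoate
Conditions: Me2NCH(Ot-Bu)2, toluene, 80 °C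
Reagents that add atoms: N,N-dimethylformamide di-tert-butyl acetal, CN(C)C(OC(C)(C)C)OC(C)(C)C
Why: Esterification by tert-butyl transfer from the amide acetal to the carboxylic acid spares the less acidic phenols and gives an ester that should survive every basic and organometallic step and fall off with acid at the end.

Step 2
Reactants: 2 tert-butyl 4-bromo-3,5-dihydroxybenzoate
Product: 3 tert-butyl 4-bromo-3-hydroxy-5-(methoxymethoxy)benzoate
Conditions: MOMCl (1 equiv), i-Pr2NEt, CH2Cl2, 0 °C
Reagents that add atoms: chloromethyl methyl ether, COCCl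
Why: Williamson-type mono-etherification of a symmetric resorcinol, in which both hydroxyls are equivalent, should give the mono-ether statistically, with unreacted diol 2 recovered and recycled.

Step 3
Reactants: 3 tert-butyl 4-bromo-3-hydroxy-5-(methoxymethoxy)benzoate, 4 ethyl (Z)-3-(4,4,5,5-tetramethyl-1,3,2-dioxaborolan-2-yl)but-2-enoate
Product: 5 tert-butyl 4-[(E)-4-ethoxy-4-oxobut-2-en-2-yl]-3-hydroxy-5-(methoxymethoxy)benzoate
Conditions: Pd(OAc)2, SPhos, K3PO4, toluene/H2O, 80 °C
Reagents that add atoms: none
Why: Suzuki–Miyaura coupling with a bulky biarylphosphine should tolerate the doubly ortho-substituted bromide and the free phenol and transfer the alkenyl group with retention, so that boron trans to the ester becomes aryl trans to the ester (E), a geometry that cannot lactonise to a coumarin.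

Step 4
Reactants: 5 tert-butyl 4-[(E)-4-ethoxy-4-oxobut-2-en-2-yl]-3-hydroxy-5-(methoxymethoxy)benzoate
Product: 6 tert-butyl 4-[(E)-4-ethoxy-4-oxobut-2-en-2-yl]-3-(methoxymethoxy)-5-[(trifluoromethylsulfonyl)oxy]benzoate
Conditions: Tf2O, pyridine, CH2Cl2, −10 °C
Reagents that add atoms: trifluoromethanesulfonic anhydride, O=S(=O)(OS(=O)(=O)C(F)(F)F)C(F)(F)F
Why: Triflate formation (O-sulfonylation of the phenol) turns the second ring oxygen into the handle for the later cross-coupling and removes the acidic OH before the hydride step.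

Step 5
Reactants: 6 tert-butyl 4-[(E)-4-ethoxy-4-oxobut-2-en-2-yl]-3-(methoxymethoxy)-5-[(trifluoromethylsulfonyl)oxy]benzoate
Product: 7 tert-butyl 4-[(R)-4-ethoxy-4-oxobutan-2-yl]-3-(methoxymethoxy)-5-[(trifluoromethylsulfonyl)oxy]benzoate
Conditions: Cu(OAc)2 (3 mol%), (R)-DTBM-SEGPHOS (3.3 mol%), (EtO)2MeSiH, t-BuOH, toluene, rt
Reagents that add atoms: none
Why: Copper hydride catalysed asymmetric conjugate reduction (1,4-hydrosilylation) of a β-aryl-β-methyl enoate, a well-tried substrate class, should deliver hydride to the Si face of the β-carbon under control of the chiral bisphosphine and so set the R ring-methyl centre, while the aryl triflate and the unconjugated tert-butyl ester are left alone.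

Step 6
Reactants: 7 tert-butyl 4-[(R)-4-ethoxy-4-oxobutan-2-yl]-3-(methoxymethoxy)-5-[(trifluoromethylsulfonyl)oxy]benzoate
Product: 8 tert-butyl 4-[(R)-4-hydroxybutan-2-yl]-3-(methoxymethoxy)-5-[(trifluoromethylsulfonyl)oxy]benzoate
Conditions: LiBH4, MeOH (1 equiv), THF, 0 °C to rt
Reagents that add atoms: none
Why: Chemoselective ester reduction with LiBH4 should take the unhindered ethyl ester to the primary alcohol and leave the tert-butyl benzoate and the aryl triflate, and the stereocentre, β to the ester, cannot epimerise.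

Step 7
Reactants: 8 tert-butyl 4-[(R)-4-hydroxybutan-2-yl]-3-(methoxymethoxy)-5-[(trifluoromethylsulfonyl)oxy]benzoate
Product: 9 tert-butyl 4-[(R)-4-bromobutan-2-yl]-3-(methoxymethoxy)-5-[(trifluoromethylsulfonyl)oxy]benzoate
Conditions: CBr4, PPh3, CH2Cl2, 0 °C
Reagents that add atoms: tetrabromomethane, BrC(Br)(Br)Br
Why: The Appel reaction converts the primary alcohol into the primary bromide under neutral conditions that spare the MOM ether, the triflate and the stereocentre.

Step 8
Reactants: 10 (S)-3-bromo-2-methylpropan-1-ol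
Product: 11 (S)-(3-bromo-2-methylpropoxy)(tert-butyl)dimethylsilane
Conditions: TBSCl, imidazole, DMF, 0 °C to rt
Reagents that add atoms: tert-butyl(chloro)dimethylsilane, CC(C)(C)[Si](C)(C)Cl
Why: Silyl ether formation protects the primary alcohol of the chiral-pool bromide, whose untouched stereocentre becomes the CH(CH3)CH2O centre of the side chain.

Step 9
Reactants: 11 (S)-(3-bromo-2-methylpropoxy)(tert-butyl)dimethylsilane, 12 (4-bromobut-1-yn-1-yl)trimethylsilane
Product: 14 (R)-tert-butyldimethyl{[2-methyl-7-(trimethylsilyl)hept-6-yn-1-yl]oxy}silane, via Grignard reagent 13 (not isolated)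
Conditions: 12, Mg, THF; then 11, Li2CuCl4 (5 mol%), THF, −10 °C to rt
Reagents that add atoms: none
Why: Copper-catalysed sp3–sp3 cross-coupling of a Grignard reagent with a primary alkyl bromide joins the four-carbon alkyne unit without touching the stereocentre, whose descriptor changes from S to R only because the former CH2Br arm loses priority.

Step 10
Reactants: 14 (R)-tert-butyldimethyl{[2-methyl-7-(trimethylsilyl)hept-6-yn-1-yl]oxy}silane
Product: 15 (R)-tert-butyldimethyl[(2-methylhept-6-yn-1-yl)oxy]silane
Conditions: K2CO3 (cat.), MeOH, rt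
Reagents that add atoms: none
Why: Base-catalysed methanolysis of the alkynyl C–Si bond (protodesilylation) frees the terminal alkyne while the alkyl TBS ether stays.

Step 11
Reactants: 15 (R)-tert-butyldimethyl[(2-methylhept-6-yn-1-yl)oxy]silane, 9 tert-butyl 4-[(R)-4-bromobutan-2-yl]-3-(methoxymethoxy)-5-[(trifluoromethylsulfonyl)oxy]benzoate
Product: 18 tert-butyl 4-[(R)-4-bromobutan-2-yl]-3-[(1E,6R)-7-(tert-butyldimethylsilyloxy)-2,6-dimethylhept-1-en-1-yl]-5-(methoxymethoxy)benzoate, via alkenylalane 16 (not isolated), via alkenylzinc chloride 17 (not isolated)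
Conditions: AlMe3, Cp2ZrCl2 (25 mol%), CH2Cl2, 0 °C to rt; volatiles removed; ZnCl2, THF; then 9, Pd(OAc)2, SPhos, THF, 50 °C
Reagents that add atoms: trimethylaluminium, C[Al](C)C
Why: Zirconium-catalysed methylalumination adds CH3 and Al syn to the alkyne with the metal on the terminal carbon, and the Negishi coupling then replaces the metal by the aryl group with retention, so that aryl ends cis to the new methyl (the E styrene the key step needs); the primary bromide should not react under these conditions.

Step 12
Reactants: 18 tert-butyl 4-[(R)-4-bromobutan-2-yl]-3-[(1E,6R)-7-(tert-butyldimethylsilyloxy)-2,6-dimethylhept-1-en-1-yl]-5-(methoxymethoxy)benzoate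
Product: 20 tert-butyl (5R,8S)-8-[(2S,6R)-7-(tert-butyldimethylsilyloxy)-6-methylheptan-2-yl]-4-(methoxymethoxy)-5-methyl-5,6,7,8-tetrahydronaphthalene-2-carboxylate, via benzylic copper species 19 (not isolated)
Conditions: Cu(OAc)2 (5 mol%), (R)-DTBM-SEGPHOS (5.5 mol%), (MeO)2MeSiH, LiOMe, THF, 40 °C
Reagents that add atoms: none
Why: Proposed new method: the bisphosphine-ligated copper hydride should add syn across the E trisubstituted styrene C=C of 18, with copper on the benzylic carbon (the regiochemistry that the aryl ring dictates in copper hydride additions to styrenes) and hydrogen on the methyl-bearing carbon, and benzylic copper species 19 should then be alkylated by the primary bromide on the neighbouring ortho arm (oxidative addition at the CH2Br carbon, then reductive elimination with retention at the copper-bearing carbon), after which LiOMe and the silane regenerate the hydride. The closest known reaction type is the copper hydride catalysed enantioselective intramolecular hydroalkylation of bromide-tethered β-monosubstituted styrenes, which gives indanes, cyclobutanes and cyclopentanes; new here are the β,β-disubstituted styrene and the six-membered carbocycle. Ring B is closed in a 6-exo-tet mode at the CH2Br carbon. The two new stereocentres (the benzylic ring CH, S, and the neighbouring chain CH–CH3, S) are formed together: their relative configuration is fixed by syn delivery of H and the ring CH2 to the E alkene and their absolute configuration by the ligand-controlled choice of alkene face, while the R methyl centre already in the bromobutyl arm is too remote to interfere and lets the ring close through a half-chair with both benzylic substituents pseudoaxial (the trans-1,4 arrangement of the target). The step needs benzylic regiochemistry and ring closure faster than protonation or β-hydride loss of 19; the aryl group should secure the first, and the ortho tether, the aprotic medium and the unhindered primary bromide the second.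

Step 13
Reactants: 20 tert-butyl (5R,8S)-8-[(2S,6R)-7-(tert-butyldimethylsilyloxy)-6-methylheptan-2-yl]-4-(methoxymethoxy)-5-methyl-5,6,7,8-tetrahydronaphthalene-2-carboxylate
Product: 21 tert-butyl (5R,8S)-8-[(2S,6R)-7-hydroxy-6-methylheptan-2-yl]-4-(methoxymethoxy)-5-methyl-5,6,7,8-tetrahydronaphthalene-2-carboxylate
Conditions: TBAF, THF, rt
Reagents that add atoms: none
Why: Fluoride-mediated desilylation removes the alkyl TBS ether, and the MOM aryl ether and the tert-butyl ester are stable to fluoride.

Step 14
Reactants: 21 tert-butyl (5R,8S)-8-[(2S,6R)-7-hydroxy-6-methylheptan-2-yl]-4-(methoxymethoxy)-5-methyl-5,6,7,8-tetrahydronaphthalene-2-carboxylate, 22 3-phenylpropanoyl chloride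
Product: 23 tert-butyl (5R,8S)-4-(methoxymethoxy)-5-methyl-8-[(2S,6R)-6-methyl-7-(3-phenylpropanoyloxy)heptan-2-yl]-5,6,7,8-tetrahydronaphthalene-2-carboxylate
Conditions: Et3N, DMAP (cat.), CH2Cl2, 0 °C
Reagents that add atoms: none
Why: Acylation of the only free hydroxyl by the acid chloride under nucleophilic catalysis (DMAP) should give the 3-phenylpropanoate cleanly.

Step 15
Reactants: 23 tert-butyl (5R,8S)-4-(methoxymethoxy)-5-methyl-8-[(2S,6R)-6-methyl-7-(3-phenylpropanoyloxy)heptan-2-yl]-5,6,7,8-tetrahydronaphthalene-2-carboxylate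
Product: 24 (5R,8S)-4-hydroxy-5-methyl-8-[(2S,6R)-6-methyl-7-(3-phenylpropanoyloxy)heptan-2-yl]-5,6,7,8-tetrahydronaphthalene-2-carboxylic acid (CNP0511546.1)
Conditions: TFA, CH2Cl2, H2O (2 equiv), 0 °C to rt
Reagents that add atoms: none
Why: Acidolysis should remove the tert-butyl ester and the MOM acetal together, while the primary alkyl ester and the four stereocentres, none of which is acid-labile, are untouched.

**Compound list**

1 | 4-bromo-3,5-dihydroxybenzoic acid | OC(=O)c1cc(O)c(Br)c(O)c1 | starting material
2 | tert-butyl 4-bromo-3,5-dihydroxybenzoate | CC(C)(C)OC(=O)c1cc(O)c(Br)c(O)c1 | intermediate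
3 | tert-butyl 4-bromo-3-hydroxy-5-(methoxymethoxy)benzoate | CC(C)(C)OC(=O)c1cc(O)c(Br)c(OCOC)c1 | intermediate
4 | ethyl (Z)-3-(4,4,5,5-tetramethyl-1,3,2-dioxaborolan-2-yl)but-2-enoate | CCOC(=O)/C=C(\C)B1OC(C)(C)C(C)(C)O1 | starting material
5 | tert-butyl 4-[(E)-4-ethoxy-4-oxobut-2-en-2-yl]-3-hydroxy-5-(methoxymethoxy)benzoate | CCOC(=O)/C=C(\C)c1c(O)cc(C(=O)OC(C)(C)C)cc1OCOC | intermediate
6 | tert-butyl 4-[(E)-4-ethoxy-4-oxobut-2-en-2-yl]-3-(methoxymethoxy)-5-[(trifluoromethylsulfonyl)oxy]benzoate | CCOC(=O)/C=C(\C)c1c(OS(=O)(=O)C(F)(F)F)cc(C(=O)OC(C)(C)C)cc1OCOC | intermediate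
7 | tert-butyl 4-[(R)-4-ethoxy-4-oxobutan-2-yl]-3-(methoxymethoxy)-5-[(trifluoromethylsulfonyl)oxy]benzoate | CCOC(=O)C[C@@H](C)c1c(OS(=O)(=O)C(F)(F)F)cc(C(=O)OC(C)(C)C)cc1OCOC | intermediate
8 | tert-butyl 4-[(R)-4-hydroxybutan-2-yl]-3-(methoxymethoxy)-5-[(trifluoromethylsulfonyl)oxy]benzoate | OCC[C@@H](C)c1c(OS(=O)(=O)C(F)(F)F)cc(C(=O)OC(C)(C)C)cc1OCOC | intermediate
9 | tert-butyl 4-[(R)-4-bromobutan-2-yl]-3-(methoxymethoxy)-5-[(trifluoromethylsulfonyl)oxy]benzoate | BrCC[C@@H](C)c1c(OS(=O)(=O)C(F)(F)F)cc(C(=O)OC(C)(C)C)cc1OCOC | intermediate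
10 | (S)-3-bromo-2-methylpropan-1-ol | C[C@H](CBr)CO | starting material
11 | (S)-(3-bromo-2-methylpropoxy)(tert-butyl)dimethylsilane | C[C@H](CBr)CO[Si](C)(C)C(C)(C)C | intermediate
12 | (4-bromobut-1-yn-1-yl)trimethylsilane | C[Si](C)(C)C#CCCBr | starting material
13 | [4-(trimethylsilyl)but-3-yn-1-yl]magnesium bromide | C[Si](C)(C)C#CCC[Mg]Br | intermediate
14 | (R)-tert-butyldimethyl{[2-methyl-7-(trimethylsilyl)hept-6-yn-1-yl]oxy}silane | C[C@H](CCCC#C[Si](C)(C)C)CO[Si](C)(C)C(C)(C)C | intermediate
15 | (R)-tert-butyldimethyl[(2-methylhept-6-yn-1-yl)oxy]silane | C[C@H](CCCC#C)CO[Si](C)(C)C(C)(C)C | intermediate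
16 | [(1E,6R)-7-(tert-butyldimethylsilyloxy)-2,6-dimethylhept-1-en-1-yl]dimethylalane | C[C@H](CCC/C(C)=C/[Al](C)C)CO[Si](C)(C)C(C)(C)C | intermediate
17 | [(1E,6R)-7-(tert-butyldimethylsilyloxy)-2,6-dimethylhept-1-en-1-yl]zinc chloride | C[C@H](CCC/C(C)=C/[Zn]Cl)CO[Si](C)(C)C(C)(C)C | intermediate
18 | tert-butyl 4-[(R)-4-bromobutan-2-yl]-3-[(1E,6R)-7-(tert-butyldimethylsilyloxy)-2,6-dimethylhept-1-en-1-yl]-5-(methoxymethoxy)benzoate | C[C@H](CCC/C(C)=C/c1cc(C(=O)OC(C)(C)C)cc(OCOC)c1[C@H](C)CCBr)CO[Si](C)(C)C(C)(C)C | intermediate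
19 | benzylic copper species from syn hydrocupration of 18 (phosphine ligand on copper omitted) | C[C@H](CCC[C@H](C)[C@H]([Cu])c1cc(C(=O)OC(C)(C)C)cc(OCOC)c1[C@H](C)CCBr)CO[Si](C)(C)C(C)(C)C | intermediate
20 | tert-butyl (5R,8S)-8-[(2S,6R)-7-(tert-butyldimethylsilyloxy)-6-methylheptan-2-yl]-4-(methoxymethoxy)-5-methyl-5,6,7,8-tetrahydronaphthalene-2-carboxylate | C[C@H](CCC[C@H](C)[C@@H]1CC[C@@H](C)c2c(OCOC)cc(C(=O)OC(C)(C)C)cc21)CO[Si](C)(C)C(C)(C)C | intermediate
21 | tert-butyl (5R,8S)-8-[(2S,6R)-7-hydroxy-6-methylheptan-2-yl]-4-(methoxymethoxy)-5-methyl-5,6,7,8-tetrahydronaphthalene-2-carboxylate | C[C@H](CCC[C@H](C)[C@@H]1CC[C@@H](C)c2c(OCOC)cc(C(=O)OC(C)(C)C)cc21)CO | intermediate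
22 | 3-phenylpropanoyl chloride | O=C(Cl)CCc1ccccc1 | starting material
23 | tert-butyl (5R,8S)-4-(methoxymethoxy)-5-methyl-8-[(2S,6R)-6-methyl-7-(3-phenylpropanoyloxy)heptan-2-yl]-5,6,7,8-tetrahydronaphthalene-2-carboxylate | C[C@H](CCC[C@H](C)[C@@H]1CC[C@@H](C)c2c(OCOC)cc(C(=O)OC(C)(C)C)cc21)COC(=O)CCc1ccccc1 | intermediate
24 | (5R,8S)-4-hydroxy-5-methyl-8-[(2S,6R)-6-methyl-7-(3-phenylpropanoyloxy)heptan-2-yl]-5,6,7,8-tetrahydronaphthalene-2-carboxylic acid (CNP0511546.1) | C[C@H](CCC[C@H](C)[C@@H]1CC[C@@H](C)c2c(O)cc(C(=O)O)cc21)COC(=O)CCc1ccccc1 | target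

**Step count and risks**

Total step count: 15. Longest linear sequence: 12 steps (steps 1–7, then 11–15).

Steps most likely to fail:

Step 12. Hydrocupration of the hindered β,β-disubstituted styrene may be too slow, so that simple reduction of the C–Br bond or protonation of the benzylic copper species (giving the uncyclised dihydro compound) overtakes ring closure; control of the alkene face may also be incomplete. The fallback uses known chemistry and runs from 18 back to 20: a reductive radical cyclisation under tin hydride conditions (Bu3SnH added slowly, AIBN, benzene, 80 °C). The primary alkyl radical formed at the CH2Br carbon should add in the 6-exo-trig mode to the aryl-bearing alkene carbon, and the resulting tertiary radical is quenched by the stannane. The benzylic centre should again form trans to the ring methyl through the diaxial half-chair, but hydrogen transfer to the chain radical is not expected to be selective, so 20 would have to be separated from its epimer at the chain CH–CH3 centre. This fallback makes no new compound (F0).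

Step 11. Methyl transfer from residual methylaluminium or methylzinc species may compete with alkenyl transfer, oxidative addition of the ortho-alkyl triflate may be slow, or the aluminium reagent may attack the tert-butyl ester. The fallback runs from 15 and 9 back to 18. The alkenylalane from the same methylalumination is quenched with I2 to give (R,E)-tert-butyl[(7-iodo-2,6-dimethylhept-6-en-1-yl)oxy]dimethylsilane F1, which is purified. Iodine–lithium exchange (t-BuLi, Et2O, −78 °C) and trapping with 2-isopropoxy-4,4,5,5-tetramethyl-1,3,2-dioxaborolane convert it into (R,E)-tert-butyl{[2,6-dimethyl-7-(4,4,5,5-tetramethyl-1,3,2-dioxaborolan-2-yl)hept-6-en-1-yl]oxy}dimethylsilane F2. F2 is then joined to triflate 9 by a Suzuki–Miyaura coupling (Pd(OAc)2, SPhos, K3PO4, THF/H2O, 50 °C), in which no methyl-metal species is present.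

Step 5. Hydride delivery to a β-carbon that carries a twisted, doubly ortho-substituted aryl group may be slow or poorly face-selective, or the triflate may be lost. The fallback runs from 3 back to 8 and makes the ring-methyl centre by asymmetric hydroformylation instead. Bromide 3 is coupled (Suzuki–Miyaura, Pd(OAc)2, SPhos, K3PO4) with 2-isopropenyl-4,4,5,5-tetramethyl-1,3,2-dioxaborolane to give tert-butyl 3-hydroxy-5-(methoxymethoxy)-4-(prop-1-en-2-yl)benzoate F3. The phenol is triflated (Tf2O, pyridine) to tert-butyl 3-(methoxymethoxy)-4-(prop-1-en-2-yl)-5-[(trifluoromethylsulfonyl)oxy]benzoate F4. Rhodium-catalysed anti-Markovnikov asymmetric hydroformylation of the 1,1-disubstituted alkene (Rh(acac)(CO)2, chiral phosphine–phosphoramidite ligand, CO/H2) gives tert-butyl 3-(methoxymethoxy)-4-[(R)-4-oxobutan-2-yl]-5-[(trifluoromethylsulfonyl)oxy]benzoate F5, and NaBH4 reduction of F5 gives alcohol 8.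

Further compounds

F0 | step 12 | none | none
F1 | step 11 | (R,E)-tert-butyl[(7-iodo-2,6-dimethylhept-6-en-1-yl)oxy]dimethylsilane | C[C@H](CCC/C(C)=C/I)CO[Si](C)(C)C(C)(C)C
F2 | step 11 | (R,E)-tert-butyl{[2,6-dimethyl-7-(4,4,5,5-tetramethyl-1,3,2-dioxaborolan-2-yl)hept-6-en-1-yl]oxy}dimethylsilane | C[C@H](CCC/C(C)=C/B1OC(C)(C)C(C)(C)O1)CO[Si](C)(C)C(C)(C)C
F3 | step 5 | tert-butyl 3-hydroxy-5-(methoxymethoxy)-4-(prop-1-en-2-yl)benzoate | CC(=C)c1c(O)cc(C(=O)OC(C)(C)C)cc1OCOC
F4 | step 5 | tert-butyl 3-(methoxymethoxy)-4-(prop-1-en-2-yl)-5-[(trifluoromethylsulfonyl)oxy]benzoate | CC(=C)c1c(OS(=O)(=O)C(F)(F)F)cc(C(=O)OC(C)(C)C)cc1OCOC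
F5 | step 5 | tert-butyl 3-(methoxymethoxy)-4-[(R)-4-oxobutan-2-yl]-5-[(trifluoromethylsulfonyl)oxy]benzoate | O=CC[C@@H](C)c1c(OS(=O)(=O)C(F)(F)F)cc(C(=O)OC(C)(C)C)cc1OCOC
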